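## Structural features

The target is a daucane-type bicycle: a cyclopentane (C1–C5) trans-fused through the C1–C5 bond to a cycloheptene (C1, C5, C6, C7, C8, C9, C10) whose trisubstituted C8=C9 alkene carries a methyl group on C8. The numbering used throughout is: C1 the methyl-bearing quaternary fusion carbon, C2 and C3 the ring methylenes, C4 the isopropyl carbinol carbon, C5 the fusion CH, C6 the salicylate-bearing carbon, then C7, C8, C9 and C10 back to C1. The four stereocentres are contiguous (C6–C5–C4 in a row, C1 bonded to C5) and are 1R,4R,5S,6S. The C1 methyl and the C4 hydroxyl lie on one face (α); H5, the isopropyl group and the C6 oxygen lie on the other (β), so the two oxygens are 1,3-anti. Fragile elements are the tertiary C4 alcohol (dehydration, and retro-aldol cleavage once C6 is a ketone), the C8=C9 alkene (no hydrogenation, ozonolysis or peracids), the doubly allylic C7 methylene in diene intermediates, and the free-phenol salicylate. The real difficulty is the all-carbon quaternary C1 in a fused seven-membered ring, and then the relay of its configuration to C4, which is 1,3 to C1 across a carbon (C5) that is sp2 for much of the route. The key step exploits two facts: C7–C8(CH3)=C9–C10 is an isoprene unit attached to the five-membered part at C6 and at C1, and the C6 oxygen can be traded for the carboxyl carbon of a diazoacetate. A vinylcarbenoid at C6 whose vinyl group is C5=C1 therefore closes the seven-membered ring and creates C1 in one catalytic asymmetric operation.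

## Logic of the disconnections

19 to 18. Cut: the acyl C–O bond at the C6 oxygen. Reason: the salicylate is the most base-sensitive group and is kept out of all earlier chemistry. Gain: a diol without arene or phenol. Demand: acylation of the secondary C6 hydroxyl beside the tertiary C4 hydroxyl, with an acyl donor that liberates the phenol itself so that no deprotection step is needed.

18 to 17. Cut: the C6–H bond (carbinol back to ketone). Reason: O4 and O6 are 1,3-anti, the pattern that internal hydride delivery from the C4 hydroxyl produces. Gain: one stereocentre fewer, and C5 becomes epimerisable so the ring fusion can settle thermodynamically. Demand: hydride must arrive on the α face, the face of the C1 methyl, so delivery has to beat the steric preference.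

17 to 14. Change: C6=O is exchanged for C6–CO2H with a C5=C6 double bond. Reason: the carboxyl carbon is the one a diazoacetate brings, and an α,β-unsaturated acid is degraded to a ketone by acyl azide rearrangement. Gain: C5 is no longer a stereocentre. Demand: rearrangement of a hindered tetrasubstituted acrylic acid, hydrolysis mild enough to spare the tertiary aldol, and C5 settling trans to the isopropyl group.

14 to 11. Cut: the O–Si bonds; the lactone C–O bond between O4 and the carboxyl carbon is restored. Reason: a C4 alkoxide cis to the ester across C5=C6 cannot be kept open, so the butenolide is the real product of the carbonyl addition and protects both functions. Gain: no separate protecting group in the addition step. Demand: ring opening and O-silylation must outrun relactonisation.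

11 to 9. Cut: the C4–isopropyl bond (and the lactone C–O bond). Reason: C4 is a ketone in the annulation product, and a 1,2-addition is the shortest way to the tertiary carbinol. Gain: the C4 stereocentre disappears, leaving only C1. Demand: addition on the face of C10, anti to the C1 methyl, with C5 still sp2, and no enolisation at C7. This is the stereochemically weakest point of the plan.

9 to 6 and 7. Cut: C6–C7 and C1–C10. Reason: C7–C8(CH3)=C9–C10 is an isoprene unit, and both bonds join it to a cyclopentenone available in three steps. Gain: the seven-membered ring, the quaternary centre and the absolute configuration all come from two achiral partners and a chiral catalyst. Demand: cyclopropanation of the methyl-bearing alkene only, the vinyl group cis to the cyclopentenyl group, and a Cope step that tolerates the inward-pointing methyl on C1.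

6 to 5. Cut: the C=N2 bond at C6. Reason: diazo transfer to an ester methylene that is also allylic. Gain: a stable ester. Demand: deprotonation at the ester methylene and not at the vinylogous positions of the enone.

5 to 3. Cut: the C5=C1 double bond (ring-forming aldol condensation). Gain: an open-chain 1,4-diketone ester. Demand: enolisation towards the ester-bearing chain and closure on the methyl ketone; the ester is re-formed after the aqueous base.

3 to 1 and 2. Cut: the C3–C4 bond. Reason: a 1,4-diketone is the direct product of conjugate addition of an acyl anion equivalent. Gain: two commercial four-carbon pieces. Demand: umpolung of the aldehyde without self-condensation.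

## Other disconnections considered

Alternative 1: The cuts are C5–C6 and C1–C10, both made on a cyclopentene that already holds the C4 carbinol. In the forward sense the bromomethylsilyl ether A1 of an enantioenriched tertiary allylic alcohol gives an α-silyl radical that adds 5-exo to C5. The resulting tertiary C1 radical is trapped by allyltributylstannane A2 on the face away from the new ring, giving the cis-fused oxasilolane A3.
- In its favour: the tether forces C6 onto the face of O4, so the C4/C5 relation is secured by ring strain and the C1 allyl group is placed relative to it in the same step. On this relay of stereochemistry to C4 and C5 the alternative is better than the chosen plan, which relies on a remote methyl group for C4.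
- Against it: A1 needs an enantioenriched tertiary allylic alcohol, so the absolute configuration comes from a stoichiometric source or a resolution and not from a catalyst. Intermolecular allylation of a tertiary radical to make a quaternary carbon competes with simple reduction. Stoichiometric tin is needed.
- Comparison: the key step builds no ring of the target. After it, silicon must be oxidised off C6, C7 and C8 attached, the C6 carbinol set separately, and the trisubstituted C8=C9 alkene closed by metathesis. On step economy and on what the key step delivers (ring, quaternary centre and absolute configuration at once) the chosen plan is stronger.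

Alternative 2: The cut is C1–C5, made by a 1,2-shift in a trans-decalin. Lewis acid (TiCl4 or Et2AlCl) opening of the C4–C5 epoxide of the ring-fusion carbinol A4 lets the C6–C1 bond migrate to C5 anti to the departing oxygen. This contracts one ring, expands the other and gives the ketol A5, which is the same compound as 17.
- In its favour: C4 comes from the epoxide oxygen and C5 from a stereospecific migration, so no face selection at C4 and no equilibration of C5 is needed. The C6 oxygen is already present, so no carboxyl has to be exchanged for oxygen. On all three points the alternative is better than the chosen plan, and trans-decalin chemistry is predictable.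
- Against it: A4 is about as complex as the target (angular methyl, tertiary fusion carbinol, a trisubstituted epoxide beside a second alkene) and still needs its own enantioselective synthesis. The required cleavage is at the less substituted epoxide carbon C5, while ionisation at the tertiary C4 and migration of C7 instead of C1 are competing paths.
- Comparison: mechanistically it is a stereospecific rearrangement against a catalyst-controlled annulation. The end game from A5 is identical to the chosen one, so the comparison rests on the route to A4, which is expected to be longer than steps 1–7 here.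

Alternative 3: The cuts are C7–C8 and C9–C10. [Rh(CO)2Cl]2 inserts into the C5–C10 bond of the ring-fused vinylcyclopropane A6, whose vinyl group is the C6 silyl enol ether. The alkyne 1-(trimethylsilyl)propyne A7 is then taken up to give the cycloheptadiene A8.
- In its favour: the C6 oxygen is present from the start, and the silyl group on the alkyne fixes the methyl on C8. On the C6 oxidation level and on the regiochemistry of the methyl group the alternative is better than the chosen plan, where isoprene must choose between its two alkenes. The transfer of C1 from an enantioenriched cyclopropane is stereospecific, which is equal to catalyst control in the chosen plan.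
- Against it: A6 is a bicyclo[3.1.0]hexane with fully substituted C1 and C5 that needs its own asymmetric cyclopropanation. A tetrasubstituted cyclopropane and an internal alkyne are demanding partners. Cleavage of the wrong cyclopropane bond would give another skeleton. Afterwards the vinylsilane must be removed and two carbonyl groups unmasked.
- Comparison: the C4/C5 problem (addition to C4 while C5 is sp2) is exactly the same as in the chosen plan, so the two are equal there. The step count is expected to be equal or higher.

Key step: step 4

Assumption on the chemistry: the sense of induction of Rh2(R-DOSP)4 with this hindered vinylcarbenoid is taken to be its usual one for terminal alkenes, which maps onto 1R. Should it be reversed, the enantiomeric prolinate catalyst is used and nothing else changes.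

## Route

Step 1
Reactants: 1 but-3-en-2-one; 2 methyl 4-oxobutanoate
Product: 3 methyl 4,7-dioxooctanoate
Conditions: 3-benzyl-5-(2-hydroxyethyl)-4-methylthiazolium chloride (10 mol %), Et3N, EtOH, 75 °C
Reagents that add atoms: none
Why: Stetter reaction: the thiazolium carbene turns the aldehyde of 2 into an acyl anion equivalent that adds to the enone 1 in conjugate fashion, giving the 1,4-diketone directly; the ester is inert.

Step 2
Reactants: 3 methyl 4,7-dioxooctanoate
Product: 5 methyl 2-(2-methyl-5-oxocyclopent-1-en-1-yl)acetate, via enone acid 4 (not isolated)
Conditions: 2% aq NaOH, reflux; HCl to pH 2, concentrate; MeOH, H2SO4 (cat.), reflux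
Reagents that add atoms: methanol, CO
Why: Intramolecular aldol condensation of a 2,5-diketone: the methylene next to the internal ketone closes on the methyl ketone and dehydration gives the tetrasubstituted 2,3-disubstituted cyclopentenone (the thermodynamic enone). Aqueous base saponifies the ester, which rules out Claisen-type closure, and Fischer esterification restores it.

Step 3
Reactants: 5 methyl 2-(2-methyl-5-oxocyclopent-1-en-1-yl)acetate
Product: 6 methyl 2-diazo-2-(2-methyl-5-oxocyclopent-1-en-1-yl)acetate
Conditions: 4-acetamidobenzenesulfonyl azide, DBU, MeCN, 0 °C to rt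
Reagents that add atoms: 4-acetamidobenzenesulfonyl azide, CC(=O)Nc1ccc(cc1)S(=O)(=O)N=[N+]=[N-]
Why: Regitz diazo transfer to a β,γ-unsaturated ester, the standard entry to vinyldiazoacetates; only the ester enolate leads to a stable diazo compound, so reversible deprotonation elsewhere is unproductive. 6 is kept cold and used promptly to avoid 1,5-electrocyclisation to a 3H-pyrazole.

Step 4
Reactants: 6 methyl 2-diazo-2-(2-methyl-5-oxocyclopent-1-en-1-yl)acetate; 7 isoprene
Product: 9 methyl (8aR)-6,8a-dimethyl-3-oxo-1,2,3,5,8,8a-hexahydroazulene-4-carboxylate, via cis-divinylcyclopropane 8 (not isolated)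
Conditions: Rh2(R-DOSP)4 (1 mol %), 7 (5 equiv), 2,2-dimethylbutane, −40 °C to rt, slow addition of 6; evaporate excess 7; PhMe, 100 °C
Reagents that add atoms: none
Why: Rh2(R-DOSP)4 (dirhodium tetrakis[N-(4-dodecylbenzenesulfonyl)-(R)-prolinate]) extrudes N2 from 6 to give a rhodium-bound donor/acceptor vinylcarbenoid at C6, which cyclopropanates the 1,1-disubstituted alkene of 7 in an asynchronous concerted step (C6–C7 first, positive charge building on the tertiary allylic C8), placing the vinyl group cis to the cyclopentenyl group in 8. A Cope rearrangement of this cis-divinylcyclopropane through a boat transition state then forms C1–C10, breaks C6–C8 and leaves the C5=C6 and C8=C9 double bonds of 9. The closest known reaction type is the dirhodium prolinate-catalysed tandem cyclopropanation/Cope rearrangement (formal (4+3) cycloaddition) of cyclic vinyldiazoacetates with 1,3-dienes. The seven-membered ring is closed by annulation, a (2+1) cycloaddition followed by a 3,3-sigmatropic ring expansion, not by an exo or endo cyclisation. C1 is the only new stereocentre: the catalyst fixes the configuration of C6 in 8, and since both vinyl groups must lie over the three-membered ring in the boat and the C5=C1 geometry is locked in the five-membered ring, one face of C1 is presented to C10 and the transfer is stereospecific, which should give 1R. The step needs regioselectivity for the methyl-bearing alkene of 7 (its higher nucleophilicity and the tertiary allylic charge), vinyl-cis diastereoselectivity (the charge-stabilising vinyl group prefers the side of the donor), and no attack at the vinylogous carbon C1 (blocked because C1 is fully substituted). The C1 methyl points into the boat, so the rearrangement is not expected at low temperature and is completed by heating once the excess diene has been removed.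

Step 5
Reactants: 9 methyl (8aR)-6,8a-dimethyl-3-oxo-1,2,3,5,8,8a-hexahydroazulene-4-carboxylate
Product: 11 tricyclic butenolide (γ-lactone between the C4 oxygen and the C6 carboxyl; 1R,4R; C5=C6 and C8=C9), via hydroxy ester 10 (not isolated)
Conditions: iPrMgCl, CeCl3, THF, −78 to 0 °C; aq NH4Cl, then rt
Reagents that add atoms: isopropylmagnesium chloride, CC(C)[Mg]Cl
Why: Organocerium 1,2-addition to the ketone, which suppresses enolisation at the doubly allylic C7 and β-hydride reduction. The reagent should enter on the β face, anti to the C1 methyl, which is the pseudo-axial group over the enone because the seven-membered ring holds C10 near the enone plane. The C4 alkoxide is cis to the ester across C5=C6 and lactonises, so the butenolide is the product and protects the tertiary oxygen; any C4 epimer is removed here.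

Step 6
Reactants: 11 tricyclic butenolide
Product: 14 (3R,8aR)-6,8a-dimethyl-3-(propan-2-yl)-3-[(triethylsilyl)oxy]-1,2,3,5,8,8a-hexahydroazulene-4-carboxylic acid, via potassium carboxylate 12 (not isolated), via bis(triethylsilyl) derivative 13 (not isolated)
Conditions: KOH, MeOH/H2O, rt, evaporate; Et3SiOTf, 2,6-lutidine, CH2Cl2, 0 °C to rt; MeOH/H2O, pH 5 buffer
Reagents that add atoms: potassium hydroxide, [K+].[OH-]; triethylsilyl trifluoromethanesulfonate, CC[Si](CC)(CC)OS(=O)(=O)C(F)(F)F
Why: Saponification opens the lactone to the (Z)-hydroxy carboxylate, and exhaustive silylation with the silyl triflate caps the hindered tertiary hydroxyl before the acid is set free, so relactonisation is blocked. The labile silyl ester is then hydrolysed selectively while the tertiary silyl ether stays.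

Step 7
Reactants: 14 (3R,8aR)-6,8a-dimethyl-3-(propan-2-yl)-3-[(triethylsilyl)oxy]-1,2,3,5,8,8a-hexahydroazulene-4-carboxylic acid
Product: 17 (3R,3aR,8aR)-3-hydroxy-6,8a-dimethyl-3-(propan-2-yl)-2,3,3a,5,8,8a-hexahydroazulen-4(1H)-one, via acyl azide 15 (not isolated), via vinyl isocyanate 16 (not isolated)
Conditions: (PhO)2P(O)N3, Et3N, PhMe, 0 °C then 80 °C; 1 M HCl, THF, 0 °C to rt
Reagents that add atoms: water, O
Why: Curtius rearrangement of the α,β-unsaturated acyl azide (concerted 1,2-shift) gives the vinyl isocyanate; aqueous acid converts it through the carbamic acid and enamine into the C6 ketone and removes the silyl ether. C5 is set under thermodynamic control through the C6 enol: the C6 carbonyl carbon settles trans to the C4 isopropyl group and cis to the hydrogen-bonding hydroxyl, which is the trans ring fusion (H5 β).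

Step 8
Reactants: 17 (3R,3aR,8aR)-3-hydroxy-6,8a-dimethyl-3-(propan-2-yl)-2,3,3a,5,8,8a-hexahydroazulen-4(1H)-one
Product: 18 (3R,3aS,4S,8aR)-6,8a-dimethyl-3-(propan-2-yl)-1,2,3,3a,4,5,8,8a-octahydroazulene-3,4-diol
Conditions: Me4NBH(OAc)3, MeCN/AcOH, −30 °C
Reagents that add atoms: none
Why: Hydroxyl-directed reduction of a β-hydroxy ketone: the C4 hydroxyl exchanges onto boron and delivers hydride internally to the α face of C6 through a six-membered chair-like transition state, giving the 1,3-anti diol (C6–OH β) against the steric shielding of that face by the C1 methyl. The mildly acidic medium avoids retro-aldol cleavage.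

Step 9
Reactants: 18 (3R,3aS,4S,8aR)-6,8a-dimethyl-3-(propan-2-yl)-1,2,3,3a,4,5,8,8a-octahydroazulene-3,4-diol
Product: 19 (3R,3aS,4S,8aR)-3-hydroxy-6,8a-dimethyl-3-(propan-2-yl)-1,2,3,3a,4,5,8,8a-octahydroazulen-4-yl 2-hydroxybenzoate
Conditions: NaN(SiMe3)2 (1.05 equiv), THF, −20 °C; 2,2-dimethyl-4H-1,3-benzodioxin-4-one, to rt; dilute aq HCl quench
Reagents that add atoms: 2,2-dimethyl-4H-1,3-benzodioxin-4-one, CC1(C)OC(=O)c2ccccc2O1
Why: Transesterification of a salicylic acid acetonide: the secondary C6 alkoxide adds to the ring carbonyl, and collapse expels acetone and the phenoxide, so the free-phenol salicylate forms in one step without a protecting group. The tertiary C4 hydroxyl is too hindered to compete, and an acyl group reaching it would migrate to the secondary oxygen.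

## Compound list

1 | but-3-en-2-one (methyl vinyl ketone) | CC(=O)C=C | starting material
2 | methyl 4-oxobutanoate | COC(=O)CCC=O | starting material
3 | methyl 4,7-dioxooctanoate | COC(=O)CCC(=O)CCC(C)=O | intermediate
4 | 2-(2-methyl-5-oxocyclopent-1-en-1-yl)acetic acid | OC(=O)CC1=C(C)CCC1=O | intermediate
5 | methyl 2-(2-methyl-5-oxocyclopent-1-en-1-yl)acetate | COC(=O)CC1=C(C)CCC1=O | intermediate
6 | methyl 2-diazo-2-(2-methyl-5-oxocyclopent-1-en-1-yl)acetate | COC(=O)C(=[N+]=[N-])C1=C(C)CCC1=O | intermediate
7 | isoprene (2-methylbuta-1,3-diene) | CC(=C)C=C | starting material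
8 | methyl (1S,2R)-2-ethenyl-2-methyl-1-(2-methyl-5-oxocyclopent-1-en-1-yl)cyclopropane-1-carboxylate | COC(=O)[C@]1(C[C@]1(C)C=C)C2=C(C)CCC2=O | intermediate
9 | methyl (8aR)-6,8a-dimethyl-3-oxo-1,2,3,5,8,8a-hexahydroazulene-4-carboxylate | COC(=O)C1=C2C(=O)CC[C@]2(C)CC=C(C)C1 | intermediate
10 | methyl (3R,8aR)-3-hydroxy-6,8a-dimethyl-3-(propan-2-yl)-1,2,3,5,8,8a-hexahydroazulene-4-carboxylate | COC(=O)C1=C2[C@](O)(C(C)C)CC[C@]2(C)CC=C(C)C1 | intermediate
11 | tricyclic butenolide: lactone of 10 between the C4 oxygen and the C6 carboxyl (1R,4R) | CC(C)[C@@]12OC(=O)C3=C1[C@](C)(CC2)CC=C(C)C3 | intermediate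
12 | potassium (3R,8aR)-3-hydroxy-6,8a-dimethyl-3-(propan-2-yl)-1,2,3,5,8,8a-hexahydroazulene-4-carboxylate | [K+].[O-]C(=O)C1=C2[C@](O)(C(C)C)CC[C@]2(C)CC=C(C)C1 | intermediate
13 | triethylsilyl (3R,8aR)-6,8a-dimethyl-3-(propan-2-yl)-3-[(triethylsilyl)oxy]-1,2,3,5,8,8a-hexahydroazulene-4-carboxylate | CC[Si](CC)(CC)OC(=O)C1=C2[C@](O[Si](CC)(CC)CC)(C(C)C)CC[C@]2(C)CC=C(C)C1 | intermediate
14 | (3R,8aR)-6,8a-dimethyl-3-(propan-2-yl)-3-[(triethylsilyl)oxy]-1,2,3,5,8,8a-hexahydroazulene-4-carboxylic acid | OC(=O)C1=C2[C@](O[Si](CC)(CC)CC)(C(C)C)CC[C@]2(C)CC=C(C)C1 | intermediate
15 | acyl azide of 14 | [N-]=[N+]=NC(=O)C1=C2[C@](O[Si](CC)(CC)CC)(C(C)C)CC[C@]2(C)CC=C(C)C1 | intermediate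
16 | vinyl isocyanate (C6–N=C=O, C4–OSiEt3) | O=C=NC1=C2[C@](O[Si](CC)(CC)CC)(C(C)C)CC[C@]2(C)CC=C(C)C1 | intermediate
17 | (3R,3aR,8aR)-3-hydroxy-6,8a-dimethyl-3-(propan-2-yl)-2,3,3a,5,8,8a-hexahydroazulen-4(1H)-one | CC1=CC[C@@]2(C)CC[C@@](O)(C(C)C)[C@@H]2C(=O)C1 | intermediate
18 | (3R,3aS,4S,8aR)-6,8a-dimethyl-3-(propan-2-yl)-1,2,3,3a,4,5,8,8a-octahydroazulene-3,4-diol | CC1=CC[C@@]2(C)CC[C@@](O)(C(C)C)[C@@H]2[C@@H](O)C1 | intermediate
19 | (3R,3aS,4S,8aR)-3-hydroxy-6,8a-dimethyl-3-(propan-2-yl)-1,2,3,3a,4,5,8,8a-octahydroazulen-4-yl 2-hydroxybenzoate | CC1=CC[C@@]2(C)CC[C@@](O)(C(C)C)[C@@H]2[C@@H](OC(=O)c2ccccc2O)C1 | target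

## Step count and least certain steps

Total: 9 steps. Longest linear sequence: 9 steps (1 and 2 to 19); 7 and all reagents are commercial.

Step 4 (key step). What may go wrong:
- leakage of the cyclopropanation to the unsubstituted vinyl group of 7, which would put the methyl on C9;
- formation of the trans-divinylcyclopropane (methyl instead of vinyl cis to the cyclopentenyl group), which rearranges only under conditions that endanger the stereochemical transfer;
- a sluggish Cope step because the C1 methyl points into the boat;
- erosion of enantioselectivity because the tetrasubstituted vinyl donor is twisted out of conjugation with the carbenoid;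
- cyclisation of 6 to a pyrazole before use.

Fallback, from 6 back to 9: the diene is changed so that only one alkene can react. 2-Methyl-3-(trimethylsilyl)buta-1,3-diene F1 is made by Kumada coupling of isopropenylmagnesium bromide with (1-bromovinyl)trimethylsilane using NiCl2(dppp). Its silylated alkene is hindered and less nucleophilic, so Rh2(DOSP)4 (whichever antipode furnishes the drawn configuration) and the same heating should give methyl (8aR)-6,8a-dimethyl-3-oxo-7-(trimethylsilyl)-1,2,3,5,8,8a-hexahydroazulene-4-carboxylate F2. Ipso-protodesilylation of the vinylsilane (CF3CO2H, CH2Cl2, 0 °C) then returns 9.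

Step 5. What may go wrong: poor facial selectivity at C4. The only control element is the 1,3-related C1 centre, and the preference for the β face rests on a conformational argument. Reduction by β-hydride transfer and enolisation at C7 are minor side paths.

Fallback, from 9 back to 17, reverses the polarity at C4:
- The C4 epimers are not separated, and steps 5 to 7 are run on the mixture. This gives 17 together with its C4,C5-diastereomer, the (3S,3aS,8aR) ketol F3.
- Dehydration of the mixture (MeSO2Cl, Et3N, then DBU; E1cB) converges on one enone, (8aR)-6,8a-dimethyl-3-(propan-2-yl)-2,5,8,8a-tetrahydroazulen-4(1H)-one F4.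
- Weitz–Scheffer epoxidation (H2O2, LiOH, MeOH) now brings the oxygen, not the carbon substituent, to C4 as the nucleophile. A preference for the α face that is wrong for the Grignard step is therefore right here, giving the C4–C5 α-epoxy ketone F5.
- SmI2 in THF/MeOH at −78 °C cleaves the C5–O bond next to the ketone and returns 17 after equilibration of C5.

Step 7 (with its preparation in step 6). What may go wrong: relactonisation if the silyl group is lost or transfers to the carboxylate during activation, and dehydration or retro-aldol cleavage of the tertiary β-hydroxy ketone during the acidic hydrolysis; incomplete equilibration at C5 is a lesser risk.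

Fallback, from 9 back to 17, exchanges the carboxyl for oxygen before the isopropyl group is added:
- Saponification (LiOH, THF/H2O) gives the keto acid (8aR)-6,8a-dimethyl-3-oxo-1,2,3,5,8,8a-hexahydroazulene-4-carboxylic acid F6.
- Curtius rearrangement with (PhO)2P(O)N3/Et3N and hydrolysis with dilute HCl give the β-diketone (8aR)-6,8a-dimethyl-1,2,5,8-tetrahydroazulene-3,4(3aH,8aH)-dione F7, largely enolised.
- O-Silylation at the C6 oxygen (t-BuMe2SiCl, imidazole) gives the C6 tert-butyldimethylsilyl enol ether of the C4 ketone F8.
- iPrMgCl/CeCl3 adds to the C4 ketone to give the tertiary carbinol silyl enol ether F9.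
- Bu4NF buffered with acetic acid releases 17 without acid that could dehydrate it.

Step 8. What may go wrong: slow exchange of the hindered tertiary hydroxyl onto boron, so that reduction is slow or undirected and hydride enters from the open β face, giving the wrong C6 configuration; retro-aldol cleavage is a minor risk.

Fallback, from 17 to 19, replaces steps 8 and 9 and uses inversion instead of directed delivery. Deliberately undirected reduction with LiBH(s-Bu)3 from the β face gives the C6-epimeric (3R,3aS,4R,8aR) diol F10. A Mitsunobu esterification with salicylic acid (PPh3, diisopropyl azodicarboxylate) then inverts C6 while forming the ester and gives 19 directly.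

Step 9. What may go wrong: incomplete acylation of the hindered C6 alkoxide, or base-induced side reactions of the diol monoanion.

Fallback, from 18 back to 19: acylation with 2-(acetyloxy)benzoyl chloride (pyridine, 4-dimethylaminopyridine) gives the 2-(acetyloxy)benzoate of 18 F11. Pyrrolidine at 0 °C then removes the phenolic acetate, which is far more reactive than the hindered alkyl benzoate, to give 19.

## Further compounds

F1 | step 4 | 2-methyl-3-(trimethylsilyl)buta-1,3-diene | CC(=C)C(=C)[Si](C)(C)C
F2 | step 4 | methyl (8aR)-6,8a-dimethyl-3-oxo-7-(trimethylsilyl)-1,2,3,5,8,8a-hexahydroazulene-4-carboxylate | COC(=O)C1=C2C(=O)CC[C@]2(C)CC([Si](C)(C)C)=C(C)C1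
F3 | step 5 | (3S,3aS,8aR)-3-hydroxy-6,8a-dimethyl-3-(propan-2-yl)-2,3,3a,5,8,8a-hexahydroazulen-4(1H)-one | CC1=CC[C@@]2(C)CC[C@](O)(C(C)C)[C@H]2C(=O)C1
F4 | step 5 | (8aR)-6,8a-dimethyl-3-(propan-2-yl)-2,5,8,8a-tetrahydroazulen-4(1H)-one | CC1=CC[C@@]2(C)CCC(C(C)C)=C2C(=O)C1
F5 | step 5 | C4–C5 α-epoxide of F4 | CC1=CC[C@@]2(C)CC[C@]3(C(C)C)O[C@]23C(=O)C1
F6 | step 7 | (8aR)-6,8a-dimethyl-3-oxo-1,2,3,5,8,8a-hexahydroazulene-4-carboxylic acid | OC(=O)C1=C2C(=O)CC[C@]2(C)CC=C(C)C1
F7 | step 7 | (8aR)-6,8a-dimethyl-1,2,5,8-tetrahydroazulene-3,4(3aH,8aH)-dione (C5 not fixed, enolised) | CC1=CC[C@@]2(C)CCC(=O)C2C(=O)C1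
F8 | step 7 | (8aR)-4-[(tert-butyldimethylsilyl)oxy]-6,8a-dimethyl-1,2,8,8a-tetrahydroazulen-3(5H)-one | CC1=CC[C@@]2(C)CCC(=O)C2=C(O[Si](C)(C)C(C)(C)C)C1
F9 | step 7 | (3R,8aR)-4-[(tert-butyldimethylsilyl)oxy]-6,8a-dimethyl-3-(propan-2-yl)-1,2,3,5,8,8a-hexahydroazulen-3-ol | CC1=CC[C@@]2(C)CC[C@@](O)(C(C)C)C2=C(O[Si](C)(C)C(C)(C)C)C1
F10 | step 8 | (3R,3aS,4R,8aR)-6,8a-dimethyl-3-(propan-2-yl)-1,2,3,3a,4,5,8,8a-octahydroazulene-3,4-diol | CC1=CC[C@@]2(C)CC[C@@](O)(C(C)C)[C@@H]2[C@H](O)C1
F11 | step 9 | (3R,3aS,4S,8aR)-3-hydroxy-6,8a-dimethyl-3-(propan-2-yl)-1,2,3,3a,4,5,8,8a-octahydroazulen-4-yl 2-(acetyloxy)benzoate | CC1=CC[C@@]2(C)CC[C@@](O)(C(C)C)[C@@H]2[C@@H](OC(=O)c2ccccc2OC(C)=O)C1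
A1 | alternative 1 | (R)-(bromomethyl)dimethyl{[3-methyl-1-(propan-2-yl)cyclopent-2-en-1-yl]oxy}silane | CC1=C[C@](CC1)(O[Si](C)(C)CBr)C(C)C
A2 | alternative 1 | allyltributylstannane | C=CC[Sn](CCCC)(CCCC)CCCC
A3 | alternative 1 | cis-fused oxasilolane cyclopentane with allyl and methyl on C1 | C=CC[C@@]1(C)CC[C@]2(C(C)C)O[Si](C)(C)C[C@H]12
A4 | alternative 2 | trans-decalin ring-fusion carbinol with C4–C5 α-epoxide, C4 isopropyl, C1 methyl and C8=C9 alkene | CC1=CC[C@@]2(C)CC[C@]3(C(C)C)O[C@@H]3[C@]2(O)C1
A5 | alternative 2 | (3R,3aR,8aR)-3-hydroxy-6,8a-dimethyl-3-(propan-2-yl)-2,3,3a,5,8,8a-hexahydroazulen-4(1H)-one | CC1=CC[C@@]2(C)CC[C@@](O)(C(C)C)[C@@H]2C(=O)C1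
A6 | alternative 3 | bicyclo[3.1.0]hexane vinylcyclopropane with C4 dioxolane, C1 methyl and C5 1-[(tert-butyldimethylsilyl)oxy]ethenyl group | C=C(O[Si](C)(C)C(C)(C)C)[C@]12C[C@@]1(C)CCC23OCCO3
A7 | alternative 3 | 1-(trimethylsilyl)propyne | CC#C[Si](C)(C)C
A8 | alternative 3 | bicyclic cycloheptadiene with C6 silyl enol ether, C9 trimethylsilyl, C8 methyl and C4 dioxolane | CC1=C([Si](C)(C)C)C[C@@]2(C)CCC3(OCCO3)C2=C(O[Si](C)(C)C(C)(C)C)C1
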